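Assumption: 2,6-dimethoxy-4-methylbenzaldehyde (1) and methyl 2,4-dihydroxy-3,6-dimethylbenzoate (4) are taken as purchasable, and carbon monoxide (6) is supplied as the gas. The target is achiral, so no configuration has to be set.

## The problem

The target 8 is a depside: two fully substituted benzene rings held together by a single ester. The ester carbonyl carbon sits on C1' of ring A (C2' OH, C3' CHO, C4' OH, C5' Cl, C6' CH3) and the ester oxygen is O4 of ring B (C1 CO2CH3, C2 OH, C3 CH3, C5 Cl, C6 CH3). There is no stereocentre and no ring to close between the halves. The task is therefore to place twelve substituents correctly and to forge one very crowded C(=O)–O bond. That bond is flanked by the C2' oxygen and C6' methyl on the acyl side and by the C3 methyl and C5 chlorine on the phenol side, so an addition–elimination esterification would pass through a tetrahedral intermediate boxed in by four ortho groups. Several groups limit the choice of reagents: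

- the depside link is an activated aryl ester that hydroxide, alkoxides and amines cleave or transesterify;
- the formyl group between two phenols is open to oxidation and to nucleophiles;
- the two aryl chlorides exclude hydrogenolytic deprotection;
- the C1 methyl ester has to survive whatever unmasks the ring A phenols.

Both rings can be traced to arenes that have only one kind of open ring position (1 and 4), so the halogens can be placed without a regiochemical choice. The feature that opens the route is that the ester carbonyl is a lone carbon atom lying between two complete arenes. It can be supplied last, as carbon monoxide 6, between an iodide at C1' and the phenol at O4.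

## Retrosynthesis

**8 to 7.** The last cut is of the two O–CH3 bonds at O2' and O4' of ring A, which leads back to the bis(methyl ether) 7. Free ring A phenols cannot be carried through the ester-forming step, because they would compete with O4 of ring B for the acyl group and give oligomers. Methyl ethers are preferred over benzyl ethers for three reasons: they come with the ring A starting material at no cost in steps, they survive halogenation and palladium catalysis, and their removal needs no hydrogenolysis that would endanger the C–Cl bonds and the formyl group. Both ethers lie ortho to a carbonyl group (the formyl group for O4', the formyl group and the depside carbonyl for O2'), so a boron trihalide can remove them by chelation. The forward step must cleave both ethers and leave the C1 methyl ester and the depside ester intact.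

**7 to 3, 5 and 6.** Both bonds to the ester carbonyl are cut, C1'–C(=O) and C(=O)–O4, giving aryl iodide 3, phenol 5 and carbon monoxide 6. Two neighbouring cuts were weighed:

- Cutting only C(=O)–O4 asks for a hexasubstituted benzoic acid. That acid has to be made and activated, and its acylation of the hindered phenol runs through the crowded tetrahedral intermediate.
- Cutting only C1'–C(=O) asks for an aryl metal species, which the formyl group does not tolerate.

The double cut halves the molecule into two single rings, each one or two steps from a purchasable compound, and forms the ester inside the coordination sphere of palladium. The forward reaction must add palladium to C–I and not to C–Cl, acylate O4 and not O2, and still turn over with two ortho substituents on each partner.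

**3 to 2 to 1.** The C–I bond and then the C–Cl bond of ring A are cut, leading to monochloride 2 and to aldehyde 1. In 1 the only two ring C–H positions are equivalent by symmetry, and every substituent directs to them: each is ortho to one methoxy group, para to the other, ortho to the methyl group and meta to the formyl group. Regiochemistry is therefore not at issue. What the forward steps must deliver is a stop after one chlorination and then iodination of the last, more crowded position. Chlorine is introduced first so that the C–I bond is never exposed to an electrophilic chlorine source that could replace iodine at the ipso carbon.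

**5 to 4.** The C5–Cl bond of ring B is cut, leading to the commodity ester 4. Its single ring C–H is ortho to O4–H and para to O2–H, so an electrophilic chlorination can go nowhere else. The forward step only has to avoid over-chlorination.

## Roads not taken

**Alternative 1:** ring B built from acyclic esters. Methyl 3-oxopentanoate A1 and methyl crotonate A2 would be combined with sodium methoxide in a Michael addition (ring bond C1–C6) followed by a Dieckmann condensation (ring bond C3–C4). The product is the racemic trans cyclohexanedione methyl 2-hydroxy-3,6-dimethyl-4-oxocyclohex-2-ene-1-carboxylate A3. Chlorinative aromatisation would then give 4 or, with excess chlorinating agent, 5 directly.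

- Merits: cheap bulk reagents, a robust annulation, and the C5 chlorine can come from the aromatisation itself. In independence from a commercial aromatic and in cost on a large scale this road is as good as or better than buying 4.
- Weak points: the two stereocentres of A3 are made only to be destroyed, and the road stops at ring B. It says nothing about ring A or about the crowded depside bond, which would still have to be made as in step 4.
- Comparison: the chosen plan sets against it that 4 is an inexpensive article of commerce one chlorination away from 5. The two or three operations of Alternative 1 therefore buy nothing for the hard part of the problem.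

**Alternative 2:** biomimetic folding of a tetraketide on the ring B oxygen. Phenol 5 would be acylated with an unhindered triketo acid equivalent to give methyl 5-chloro-2-hydroxy-3,6-dimethyl-4-[(3,5,7-trioxooctanoyl)oxy]benzoate A4. Weak base would then bring about the intramolecular aldol of chain C2 onto the C7 ketone and dehydration, forming C1'–C6' and closing ring A as methyl 5-chloro-4-[(2,4-dihydroxy-6-methylbenzoyl)oxy]-2-hydroxy-3,6-dimethylbenzoate A5.

- Merits: the crowded ester is formed while its acyl side is still an open chain, so acylation of O4 is easy. No transition metal, no carbon monoxide and no protecting group are needed. In these respects it is better than the chosen plan.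
- Weak points:
  - In A4 the aryloxide of 5 is an excellent leaving group. Lactonisation of the C5 enol onto the ester carbonyl (a 4-hydroxy-2-pyrone) and the Claisen mode of cyclisation both expel the phenol and compete with the wanted aldol mode.
  - A5 lacks both the C5' chlorine and the C3' formyl group. Ring A of A5 has two open positions, each ortho or para to both phenols, so the two electrophilic substitutions that follow each face a regiochemical choice.
  - With preparation of the chain donor, the count rises to at least six or seven steps.
- Comparison: the chosen plan places both ring A substituents before the coupling, on a symmetrical aldehyde where no choice exists. It pays for this with a palladium step and a deprotection.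

**Alternative 3:** Diels–Alder benzannulation of ring A. Phenol 5 would be acylated to methyl 4-(but-2-ynoyloxy)-5-chloro-2-hydroxy-3,6-dimethylbenzoate A6. This would be heated with 4-chloro-1-methoxy-1,3-bis(trimethylsilyloxy)buta-1,3-diene A7. Cycloaddition forms C1'–C2' and C5'–C6', and loss of methanol and the silyl groups gives methyl 5-chloro-4-[(3-chloro-4,6-dihydroxy-2-methylbenzoyl)oxy]-2-hydroxy-3,6-dimethylbenzoate A8. A final formylation at C3' would complete the target.

- Merits: the ester is again made on an unhindered acyl group. The diene delivers the C5' chlorine with the regiochemistry dictated by the polarised partners. A8 has a single aromatic C–H in the whole molecule, so the late formylation has no regiochemical alternative. In freedom from protecting groups and from palladium it is better than the chosen plan, and in regiocontrol it is its equal.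
- Weak points:
  - A7 is hydrolytically labile and must be made by two silylations of a chlorinated β-keto ester.
  - The β-methyl group makes A6 a sluggish dienophile. At the temperature then needed, silyl migration, decomposition of A7 and open-chain Mukaiyama–Michael addition compete.
  - The last step is a Rieche or Gattermann formylation with a strong Lewis acid on the finished depside, at a ring deactivated by chlorine and the acyl group.
  - The count is about seven operations.
- Comparison: the chosen plan needs five steps and brings ring A in complete. It has to set against this its own two uncertainties, the doubly hindered carbonylation and the double demethylation.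

Key step: step 4

## Route

Step 1
Reactants: 1 2,6-dimethoxy-4-methylbenzaldehyde
Product: 2 3-chloro-2,6-dimethoxy-4-methylbenzaldehyde
Conditions: NCS (1.05 equiv), MeCN, 50 °C
Reagents that add atoms: N-chlorosuccinimide, O=C1CCC(=O)N1Cl
Why: Electrophilic aromatic chlorination at one of the two symmetry-equivalent ring C–H positions, each ortho to one methoxy group, para to the other, ortho to the methyl group and meta to the formyl group. The first chlorine deactivates the ring and twists the neighbouring methoxy group out of conjugation, so with one equivalent of reagent the reaction should stop at the monochloride.

Step 2
Reactants: 2 3-chloro-2,6-dimethoxy-4-methylbenzaldehyde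
Product: 3 3-chloro-5-iodo-2,6-dimethoxy-4-methylbenzaldehyde
Conditions: NIS (1.2 equiv), CF3CO2H–MeCN, 25 → 50 °C
Reagents that add atoms: N-iodosuccinimide, O=C1CCC(=O)N1I
Why: Acid-activated electrophilic aromatic iodination at the only ring C–H left, which is still ortho and para to the two methoxy groups. The aldehyde and the aryl chloride are inert to the iodinating agent, and since chlorine is already in place the C–I bond never meets an electrophilic chlorine source.

Step 3
Reactants: 4 methyl 2,4-dihydroxy-3,6-dimethylbenzoate
Product: 5 methyl 5-chloro-2,4-dihydroxy-3,6-dimethylbenzoate
Conditions: SO2Cl2 (1.05 equiv), CH2Cl2–Et2O, 0 → 25 °C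
Reagents that add atoms: sulfuryl chloride, O=S(=O)(Cl)Cl
Why: Electrophilic aromatic chlorination of a resorcinol-type ring at C5, its single open position, ortho to O4–H and para to O2–H. One equivalent of reagent at low temperature should avoid ipso attack at the methyl-bearing carbons.

Step 4
Reactants: 3 3-chloro-5-iodo-2,6-dimethoxy-4-methylbenzaldehyde; 5 methyl 5-chloro-2,4-dihydroxy-3,6-dimethylbenzoate (1.2 equiv); 6 carbon monoxide
Product: 7 methyl 5-chloro-4-[(3-chloro-5-formyl-4,6-dimethoxy-2-methylbenzoyl)oxy]-2-hydroxy-3,6-dimethylbenzoate
Conditions: Pd(OAc)2 (5 mol %), Xantphos (6 mol %), Et3N (3 equiv), CO (1 atm), toluene, 90 °C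
Reagents that add atoms: carbon monoxide (compound 6), [C-]#[O+]
Why: Heck-type carbonylative esterification (palladium-catalysed aryloxycarbonylation of an aryl iodide with a phenol), a known reaction type applied here to a doubly hindered pair. Pd(OAc)2 is reduced in the flask to zerovalent palladium bound by Xantphos, which inserts into the C1'–I bond of 3; that bond is far weaker than either C–Cl bond, so both chlorides should stay. CO then inserts to give an aroyl complex of divalent palladium, a migration that ortho substituents speed up because it relieves crowding at the metal. Et3N deprotonates O4–H of 5, the phenoxide takes the place of iodide on palladium, and C–O reductive elimination, favoured by the wide bite angle of Xantphos, releases 7 and returns zerovalent palladium. The C1'–C(=O) and C(=O)–O4 bonds therefore form in one operation at the metal, not through a tetrahedral intermediate boxed in by the C2' methoxy, C6' methyl, C3 methyl and C5 chlorine groups. No ring is closed and no stereocentre is created. Site selectivity rests on the substrate: O4–H is the more acidic hydroxyl (ortho chlorine, para ester) and is free, whereas O2–H is locked in a hydrogen bond to the C1 ester carbonyl; ring A carries no free hydroxyl, so 3 cannot acylate itself. The formyl group, the methyl ethers and the methyl ester are spectators under a tertiary amine base.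

Step 5
Reactants: 7 methyl 5-chloro-4-[(3-chloro-5-formyl-4,6-dimethoxy-2-methylbenzoyl)oxy]-2-hydroxy-3,6-dimethylbenzoate
Product: 8 methyl 5-chloro-4-[(3-chloro-5-formyl-4,6-dihydroxy-2-methylbenzoyl)oxy]-2-hydroxy-3,6-dimethylbenzoate
Conditions: BCl3 (6 equiv), CH2Cl2, −78 → 0 °C; then H2O
Reagents that add atoms: none
Why: Chelation-assisted Lewis acid cleavage of aryl methyl ethers ortho to carbonyl groups: boron bound to the formyl oxygen reaches O4', boron bound to the depside carbonyl reaches O2', and chloride removes each methyl group as chloromethane through a six-membered chelate. Both ethers are flanked on two sides and twisted out of conjugation, which labilises them further, whereas the C1 methyl ester and the aryl ester react far more slowly at or below 0 °C. Aqueous work-up frees the phenols from boron.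

## Compound list

1 | 2,6-dimethoxy-4-methylbenzaldehyde | COc1cc(C)cc(OC)c1C=O | starting material
2 | 3-chloro-2,6-dimethoxy-4-methylbenzaldehyde | COc1cc(C)c(Cl)c(OC)c1C=O | intermediate
3 | 3-chloro-5-iodo-2,6-dimethoxy-4-methylbenzaldehyde | COc1c(C=O)c(OC)c(Cl)c(C)c1I | intermediate
4 | methyl 2,4-dihydroxy-3,6-dimethylbenzoate | COC(=O)c1c(C)cc(O)c(C)c1O | starting material
5 | methyl 5-chloro-2,4-dihydroxy-3,6-dimethylbenzoate | COC(=O)c1c(C)c(Cl)c(O)c(C)c1O | intermediate
6 | carbon monoxide | [C-]#[O+] | starting material
7 | methyl 5-chloro-4-[(3-chloro-5-formyl-4,6-dimethoxy-2-methylbenzoyl)oxy]-2-hydroxy-3,6-dimethylbenzoate | COC(=O)c1c(C)c(Cl)c(OC(=O)c2c(C)c(Cl)c(OC)c(C=O)c2OC)c(C)c1O | intermediate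
8 | methyl 5-chloro-4-[(3-chloro-5-formyl-4,6-dihydroxy-2-methylbenzoyl)oxy]-2-hydroxy-3,6-dimethylbenzoate | COC(=O)c1c(C)c(Cl)c(OC(=O)c2c(C)c(Cl)c(O)c(C=O)c2O)c(C)c1O | target

## Step count and risks

Total steps: 5. Longest linear sequence: 4 steps (steps 1, 2, 4 and 5); step 3 is the one-step branch to ring B.

**Step 4 (key step).** The most likely failure is slow capture of the aroyl complex of divalent palladium by the hindered, weakly nucleophilic phenoxide. Reduction of the C–I bond, capture of the aroyl group by traces of water, or decay of the catalyst to palladium metal would then take over. Acylation at O2 is a lesser concern.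

Fallback, from 3 back to 7: the carbonylation is kept but the crowded C–O bond is made by another mechanism. Compound 3 would be hydroxycarbonylated (Pd(OAc)2, Xantphos, CO, H2O, Et3N, dioxane), in which water, the smallest nucleophile available, captures the aroyl complex. This gives 3-chloro-5-formyl-4,6-dimethoxy-2-methylbenzoic acid F1. F1 and phenol 5 would then be joined with trifluoroacetic anhydride in toluene at room temperature. The reaction runs through the mixed anhydride and the linear aroyl cation that 2,6-disubstituted benzoic acids form readily, so the crowded tetrahedral intermediate is avoided. The sequence rejoins the route at 7.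

**Step 5.** The cleavage may stall after one ether, because the formyl oxygen becomes tied into the first boron chelate and no longer assists the second cleavage. Forcing it may bring loss of the C1 methyl ester or of the depside link. A stronger Lewis acid (BBr3 or AlCl3) would be a change of conditions only.

Fallback, from 3 back to 8: the ether cleavage is moved ahead of the coupling and acid-labile acetals are carried instead.
- BBr3 in CH2Cl2 would convert 3 into 3-chloro-2,6-dihydroxy-5-iodo-4-methylbenzaldehyde F2, a substrate without esters.
- Chloromethyl methyl ether and iPr2NEt would give 3-chloro-5-iodo-2,6-bis(methoxymethoxy)-4-methylbenzaldehyde F3.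
- Coupling with 5 and 6 under the conditions of step 4 would give methyl 5-chloro-4-{[3-chloro-5-formyl-4,6-bis(methoxymethoxy)-2-methylbenzoyl]oxy}-2-hydroxy-3,6-dimethylbenzoate F4.
- Dilute HCl in THF–water at room temperature would remove both acetals without touching either ester and arrive at 8.

**Step 2.** Iodination may be incomplete at a position wedged between a methoxy and a methyl group on a ring that the first chlorine has deactivated. Aromatic iodination is also reversible in strong acid, so prolonged heating could bring protodeiodination or iodine migration.

Fallback, from 2 back to 7: the halogen handle is changed. Bromination of 2 with N-bromosuccinimide in MeCN is more strongly driven and not reversible, and would give 3-bromo-5-chloro-2,6-dimethoxy-4-methylbenzaldehyde F5. F5 would enter the carbonylative coupling with 5 and 6 in place of 3, with the same Pd(OAc)2–Xantphos catalyst at 100 °C. Oxidative addition at C–Br is still far faster than at C–Cl. The sequence rejoins the route at 7.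

## Further compounds

F1 | step 4 | 3-chloro-5-formyl-4,6-dimethoxy-2-methylbenzoic acid | COc1c(C=O)c(OC)c(Cl)c(C)c1C(=O)O
F2 | step 5 | 3-chloro-2,6-dihydroxy-5-iodo-4-methylbenzaldehyde | Oc1c(C=O)c(O)c(Cl)c(C)c1I
F3 | step 5 | 3-chloro-5-iodo-2,6-bis(methoxymethoxy)-4-methylbenzaldehyde | COCOc1c(C=O)c(OCOC)c(Cl)c(C)c1I
F4 | step 5 | methyl 5-chloro-4-{[3-chloro-5-formyl-4,6-bis(methoxymethoxy)-2-methylbenzoyl]oxy}-2-hydroxy-3,6-dimethylbenzoate | COC(=O)c1c(C)c(Cl)c(OC(=O)c2c(C)c(Cl)c(OCOC)c(C=O)c2OCOC)c(C)c1O
F5 | step 2 | 3-bromo-5-chloro-2,6-dimethoxy-4-methylbenzaldehyde | COc1c(C=O)c(OC)c(Cl)c(C)c1Br
A1 | alternative 1 | methyl 3-oxopentanoate | CCC(=O)CC(=O)OC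
A2 | alternative 1 | methyl crotonate (methyl (E)-but-2-enoate) | C/C=C/C(=O)OC
A3 | alternative 1 | methyl (1R*,6S*)-2-hydroxy-3,6-dimethyl-4-oxocyclohex-2-ene-1-carboxylate (racemic trans, one enantiomer drawn) | COC(=O)[C@@H]1[C@@H](C)CC(=O)C(C)=C1O
A4 | alternative 2 | methyl 5-chloro-2-hydroxy-3,6-dimethyl-4-[(3,5,7-trioxooctanoyl)oxy]benzoate | COC(=O)c1c(C)c(Cl)c(OC(=O)CC(=O)CC(=O)CC(C)=O)c(C)c1O
A5 | alternative 2 | methyl 5-chloro-4-[(2,4-dihydroxy-6-methylbenzoyl)oxy]-2-hydroxy-3,6-dimethylbenzoate | COC(=O)c1c(C)c(Cl)c(OC(=O)c2c(C)cc(O)cc2O)c(C)c1O
A6 | alternative 3 | methyl 4-(but-2-ynoyloxy)-5-chloro-2-hydroxy-3,6-dimethylbenzoate | COC(=O)c1c(C)c(Cl)c(OC(=O)C#CC)c(C)c1O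
A7 | alternative 3 | 4-chloro-1-methoxy-1,3-bis(trimethylsilyloxy)buta-1,3-diene (double-bond geometry not specified) | COC(O[Si](C)(C)C)=CC(O[Si](C)(C)C)=CCl
A8 | alternative 3 | methyl 5-chloro-4-[(3-chloro-4,6-dihydroxy-2-methylbenzoyl)oxy]-2-hydroxy-3,6-dimethylbenzoate | COC(=O)c1c(C)c(Cl)c(OC(=O)c2c(C)c(Cl)c(O)cc2O)c(C)c1O
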